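**Plan**

- Retrosynthetic cuts: the five O–benzyl bonds, then C3–C4 and O1–C2 of ring C of flavanone unit 1 (the unit with the free phloroglucinol ring A). This splits the molecule into an o-quinoid ketene (from a salicylate acetonide) and a 4-aryloxystyrene that carries the complete flavanone unit 2. Further back: vinyl from diazonium from nitro, the C2''–C1''' bond (aryl to chromone), the C4'–O–C6'' diaryl ether (SNAr) and the C6''–O bond (para-hydroxylation of a phloroacetophenone).
- Enabling feature: in unit 1 the atoms O1–C8a–C4a–C4(=O) are a salicyloyl unit on ring A. Dearomatised, they are the four-atom heterodiene O=C–C=C(=O) of a 6-(oxomethylidene)cyclohexa-2,4-dienone. C2–C3 with the para-oxygenated ring B is an electron-rich styrene C=C. Ring C is therefore a hetero-[4+2] adduct whose formation rearomatises ring A.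
- Forward order: ring A of unit 2 is hydroxylated and O-arylated, ring C of unit 2 is closed as a chromone, ring B of unit 2 is added to it, and the nitro group is turned into the vinyl group. Ring C of unit 1 is closed last, in the step that also joins the two halves; global debenzylation ends the route.
- Stereochemistry: C-2'' (S) from ligand control in the Pd-catalysed conjugate arylation; C-2 (S) from a chiral Brønsted acid in the key cycloaddition. No later step uses base, so neither flavanone is opened to its chalcone.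

Key step: step 8

Remark: the configuration of the chiral palladium catalyst is assigned by analogy with the usual sense of induction of its class; should a model run show the opposite sense, the enantiomeric catalyst is used. Step 8 is written for the enantiomer of the chiral acid that delivers the drawn configuration in a model run.

**Step 1**
Reactants: 1 1-[4,6-bis(benzyloxy)-2-hydroxyphenyl]ethan-1-one
Product: 3 1-[4,6-bis(benzyloxy)-2,5-dihydroxyphenyl]ethan-1-one, via aryl sulfate 2 (not isolated)
Conditions: K2S2O8, aq KOH, pyridine, 10 °C to rt; then conc. HCl, toluene, 80 °C, N2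
Reagents that add atoms: potassium peroxodisulfate [K+].[K+].[O-]S(=O)(=O)OOS(=O)(=O)[O-]
Why: Elbs persulfate oxidation, in which the phenoxide of 1 attacks a peroxide oxygen through C-5, the only free position para to the phenoxide oxygen, and the aryl sulfate 2 is then hydrolysed by acid to the hydroquinone while benzyl ethers and acetyl group stay untouched.

**Step 2**
Reactants: 3 1-[4,6-bis(benzyloxy)-2,5-dihydroxyphenyl]ethan-1-one; 4 1-fluoro-4-nitrobenzene
Product: 5 1-[4,6-bis(benzyloxy)-2-hydroxy-5-(4-nitrophenoxy)phenyl]ethan-1-one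
Conditions: K2CO3, DMF, 25–40 °C, N2
Reagents that add atoms: none
Why: SNAr (addition–elimination through a Meisenheimer adduct) on the nitro-activated fluoroarene, selective for the 5-oxygen because the 2-hydroxy group is held in a hydrogen bond to the acetyl carbonyl, as in the known selective 5-O-alkylation of such hydroquinones.

**Step 3**
Reactants: 5 1-[4,6-bis(benzyloxy)-2-hydroxy-5-(4-nitrophenoxy)phenyl]ethan-1-one
Product: 7 5,7-bis(benzyloxy)-6-(4-nitrophenoxy)-4H-chromen-4-one, via enaminone 6 (not isolated)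
Conditions: Me2NCH(OMe)2, toluene, 95 °C; then conc. HCl, CH2Cl2, rt
Reagents that add atoms: N,N-dimethylformamide dimethyl acetal COC(OC)N(C)C
Why: Standard chromone synthesis from a 2'-hydroxyacetophenone, in which condensation at the methyl ketone gives the enaminone and acid then induces addition of the phenol and loss of dimethylamine.

**Step 4**
Reactants: 7 5,7-bis(benzyloxy)-6-(4-nitrophenoxy)-4H-chromen-4-one; 8 [4-(benzyloxy)phenyl]boronic acid
Product: 9 (2S)-5,7-bis(benzyloxy)-2-[4-(benzyloxy)phenyl]-6-(4-nitrophenoxy)-2,3-dihydro-4H-chromen-4-one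
Conditions: Pd(OCOCF3)2 (10 mol%), (R)-4-tert-butyl-2-(pyridin-2-yl)-4,5-dihydrooxazole (12 mol%), NH4PF6, H2O, ClCH2CH2Cl, 60 °C
Reagents that add atoms: none
Why: Palladium-catalysed asymmetric conjugate addition of an arylboronic acid to a chromone (aryl–palladium insertion into C2''=C3'', then protonolysis of the enolate), in which the tert-butyl group of the pyridine–oxazoline ligand blocks one face so that C-2'' should be set S by catalyst control, with nitroarene and benzyl ethers tolerated.

**Step 5**
Reactants: 9 (2S)-5,7-bis(benzyloxy)-2-[4-(benzyloxy)phenyl]-6-(4-nitrophenoxy)-2,3-dihydro-4H-chromen-4-one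
Product: 10 (2S)-6-(4-aminophenoxy)-5,7-bis(benzyloxy)-2-[4-(benzyloxy)phenyl]-2,3-dihydro-4H-chromen-4-one
Conditions: H2 (1 atm), 5% Pt/C (sulfided), EtOAc, rt
Reagents that add atoms: none
Why: Chemoselective catalytic hydrogenation of the nitro group over sulfided platinum, which should leave benzyl ethers and the aryl ketone alone and, being neutral, should not touch C-2''.

**Step 6**
Reactants: 10 (2S)-6-(4-aminophenoxy)-5,7-bis(benzyloxy)-2-[4-(benzyloxy)phenyl]-2,3-dihydro-4H-chromen-4-one
Product: 12 (2S)-5,7-bis(benzyloxy)-2-[4-(benzyloxy)phenyl]-6-(4-ethenylphenoxy)-2,3-dihydro-4H-chromen-4-one, via diazonium tetrafluoroborate 11 (not isolated)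
Conditions: t-BuONO (1.05 equiv), HBF4·OEt2, THF, −10 °C; then CH2=CHBF3K, Pd(OAc)2 (2 mol%), 1,4-dioxane/MeOH, rt
Reagents that add atoms: potassium vinyltrifluoroborate [K+].F[B-](F)(F)C=C (vinyl group of 12); tert-butyl nitrite CC(C)(C)ON=O and tetrafluoroboric acid [H+].F[B-](F)(F)F (atoms held only by intermediate 11)
Why: Diazotisation followed by base-free palladium-catalysed cross-coupling of the arenediazonium salt with the vinyltrifluoroborate (oxidative addition to zerovalent palladium with loss of N2, transmetalation, reductive elimination) should give the styrene without any base that could open the flavanone.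

**Step 7**
Reactants: 13 5,7-dihydroxy-2,2-dimethyl-4H-1,3-benzodioxin-4-one
Product: 14 5,7-bis(benzyloxy)-2,2-dimethyl-4H-1,3-benzodioxin-4-one
Conditions: BnBr, K2CO3, DMF, 60 °C
Reagents that add atoms: benzyl bromide BrCc1ccccc1
Why: Williamson etherification of both phenols (the chelated 5-OH needs DMF and warming), with the ketal ester stable to carbonate.

**Step 8**
Reactants: 12 (2S)-5,7-bis(benzyloxy)-2-[4-(benzyloxy)phenyl]-6-(4-ethenylphenoxy)-2,3-dihydro-4H-chromen-4-one; 14 5,7-bis(benzyloxy)-2,2-dimethyl-4H-1,3-benzodioxin-4-one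
Product: 16 (2S)-5,7-bis(benzyloxy)-2-[4-({(2S)-5,7-bis(benzyloxy)-2-[4-(benzyloxy)phenyl]-4-oxo-3,4-dihydro-2H-chromen-6-yl}oxy)phenyl]-2,3-dihydro-4H-chromen-4-one, via o-quinoid ketene 15 (not isolated)
Conditions: hν (300 nm lamps, Pyrex), 14 (5 equiv), N-triflylphosphoramide of 3,3'-bis(2,4,6-triisopropylphenyl)-5,5',6,6',7,7',8,8'-octahydro-1,1'-bi-2-naphthol (15 mol%, as the single enantiomer that gives S at C-2), dry toluene, −40 °C
Reagents that add atoms: none
Why: Proposed new method: 300 nm excitation of the salicylate ketal 14 expels acetone by retro-[4+2] and gives the dearomatised o-quinoid ketene 15 (untrapped 15 recombines with acetone to 14), whose heterodiene O=C8a–C4a=C4(=O) is captured by the vinyl group of 12 in an inverse-electron-demand hetero-[4+2] driven by rearomatisation of ring A; the terminal CH2 bonds to the ketene carbon (C3–C4) and the benzylic carbon, whose positive charge the para-aryloxy group stabilises, bonds to the dienone oxygen (O1–C2), which fixes the regiochemistry. The closest known reaction types are the photochemical acylation of alcohols by quinoketenes from benzodioxinones, the [4+2] cycloaddition of acylketenes with electron-rich alkenes, and the chiral N-triflylphosphoramide-catalysed [4+2] of o-quinone methides with styrenes; their combination on a styrene C=C is not known. Ring C of unit 1 is the only ring closed, by an intermolecular asynchronous [4+2] cycloaddition whose second bond is the O1–C2 closure onto the benzylic cation. The new stereocentre C-2 should be set S by catalyst control: the chiral acid protonates the dienone oxygen of 15 faster than the uncatalysed cycloaddition can occur, and the resulting 2-hydroxyaroylium phosphoramide ion pair, with the phenolic OH hydrogen-bonded to the anion, exposes one face to the styrene. The step needs chemoselectivity for the styrene C=C over the benzyloxy arenes (secured by its much higher π-nucleophilicity), photochemical selectivity (the acid and the styrene chromophore absorb below 300 nm, and the five-fold excess of 14 shields the flavanone chromophore of unit 2 as an inner filter), and facial selectivity (secured by the catalyst pocket at low temperature), while the remote C-2'' centre neither helps nor interferes.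

**Step 9**
Reactants: 16 (2S)-5,7-bis(benzyloxy)-2-[4-({(2S)-5,7-bis(benzyloxy)-2-[4-(benzyloxy)phenyl]-4-oxo-3,4-dihydro-2H-chromen-6-yl}oxy)phenyl]-2,3-dihydro-4H-chromen-4-one
Product: 17 (2S)-5,7-dihydroxy-2-[4-({(2S)-5,7-dihydroxy-2-(4-hydroxyphenyl)-4-oxo-3,4-dihydro-2H-chromen-6-yl}oxy)phenyl]-2,3-dihydro-4H-chromen-4-one
Conditions: H2 (1 atm), 10% Pd/C, EtOAc/MeOH, rt
Reagents that add atoms: none
Why: Hydrogenolysis of the five benzyl aryl ethers under neutral conditions at room temperature should leave the aryl ketones, the diaryl ether and the ring C–O bonds at C-2 and C-2'' intact and, being free of acid and base, should not open either flavanone to its chalcone, so both S centres are kept.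

**Compound list**

1 | 1-[4,6-bis(benzyloxy)-2-hydroxyphenyl]ethan-1-one | CC(=O)c1c(O)cc(OCc2ccccc2)cc1OCc1ccccc1 | starting material
2 | potassium 3-acetyl-2,6-bis(benzyloxy)-4-hydroxyphenyl sulfate | CC(=O)c1c(O)cc(OCc2ccccc2)c(OS(=O)(=O)[O-])c1OCc1ccccc1.[K+] | intermediate
3 | 1-[4,6-bis(benzyloxy)-2,5-dihydroxyphenyl]ethan-1-one | CC(=O)c1c(O)cc(OCc2ccccc2)c(O)c1OCc1ccccc1 | intermediate
4 | 1-fluoro-4-nitrobenzene | O=[N+]([O-])c1ccc(F)cc1 | starting material
5 | 1-[4,6-bis(benzyloxy)-2-hydroxy-5-(4-nitrophenoxy)phenyl]ethan-1-one | CC(=O)c1c(O)cc(OCc2ccccc2)c(Oc2ccc(cc2)[N+](=O)[O-])c1OCc1ccccc1 | intermediate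
6 | (E)-1-[4,6-bis(benzyloxy)-2-hydroxy-5-(4-nitrophenoxy)phenyl]-3-(dimethylamino)prop-2-en-1-one | CN(C)/C=C/C(=O)c1c(O)cc(OCc2ccccc2)c(Oc2ccc(cc2)[N+](=O)[O-])c1OCc1ccccc1 | intermediate
7 | 5,7-bis(benzyloxy)-6-(4-nitrophenoxy)-4H-chromen-4-one | O=c1ccoc2cc(OCc3ccccc3)c(Oc3ccc(cc3)[N+](=O)[O-])c(OCc3ccccc3)c12 | intermediate
8 | [4-(benzyloxy)phenyl]boronic acid | OB(O)c1ccc(OCc2ccccc2)cc1 | starting material
9 | (2S)-5,7-bis(benzyloxy)-2-[4-(benzyloxy)phenyl]-6-(4-nitrophenoxy)-2,3-dihydro-4H-chromen-4-one | O=C1C[C@@H](c2ccc(OCc3ccccc3)cc2)Oc2cc(OCc3ccccc3)c(Oc3ccc(cc3)[N+](=O)[O-])c(OCc3ccccc3)c12 | intermediate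
10 | (2S)-6-(4-aminophenoxy)-5,7-bis(benzyloxy)-2-[4-(benzyloxy)phenyl]-2,3-dihydro-4H-chromen-4-one | O=C1C[C@@H](c2ccc(OCc3ccccc3)cc2)Oc2cc(OCc3ccccc3)c(Oc3ccc(N)cc3)c(OCc3ccccc3)c12 | intermediate
11 | 4-({(2S)-5,7-bis(benzyloxy)-2-[4-(benzyloxy)phenyl]-4-oxo-3,4-dihydro-2H-chromen-6-yl}oxy)benzenediazonium tetrafluoroborate | O=C1C[C@@H](c2ccc(OCc3ccccc3)cc2)Oc2cc(OCc3ccccc3)c(Oc3ccc(cc3)[N+]#N)c(OCc3ccccc3)c12.F[B-](F)(F)F | intermediate
12 | (2S)-5,7-bis(benzyloxy)-2-[4-(benzyloxy)phenyl]-6-(4-ethenylphenoxy)-2,3-dihydro-4H-chromen-4-one | O=C1C[C@@H](c2ccc(OCc3ccccc3)cc2)Oc2cc(OCc3ccccc3)c(Oc3ccc(C=C)cc3)c(OCc3ccccc3)c12 | intermediate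
13 | 5,7-dihydroxy-2,2-dimethyl-4H-1,3-benzodioxin-4-one | CC1(C)OC(=O)c2c(O)cc(O)cc2O1 | starting material
14 | 5,7-bis(benzyloxy)-2,2-dimethyl-4H-1,3-benzodioxin-4-one | CC1(C)OC(=O)c2c(OCc3ccccc3)cc(OCc3ccccc3)cc2O1 | intermediate
15 | 3,5-bis(benzyloxy)-6-(oxomethylidene)cyclohexa-2,4-dien-1-one | O=C=C1C(=O)C=C(OCc2ccccc2)C=C1OCc1ccccc1 | intermediate
16 | (2S)-5,7-bis(benzyloxy)-2-[4-({(2S)-5,7-bis(benzyloxy)-2-[4-(benzyloxy)phenyl]-4-oxo-3,4-dihydro-2H-chromen-6-yl}oxy)phenyl]-2,3-dihydro-4H-chromen-4-one | O=C1C[C@@H](c2ccc(Oc3c(OCc4ccccc4)cc4c(c3OCc3ccccc3)C(=O)C[C@@H](c3ccc(OCc5ccccc5)cc3)O4)cc2)Oc2cc(OCc3ccccc3)cc(OCc3ccccc3)c21 | intermediate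
17 | (2S)-5,7-dihydroxy-2-[4-({(2S)-5,7-dihydroxy-2-(4-hydroxyphenyl)-4-oxo-3,4-dihydro-2H-chromen-6-yl}oxy)phenyl]-2,3-dihydro-4H-chromen-4-one | O=C1C[C@@H](c2ccc(Oc3c(O)cc4c(c3O)C(=O)C[C@@H](c3ccc(O)cc3)O4)cc2)Oc2cc(O)cc(O)c21 | target

**Step count and risks**

Total steps: 9. Longest linear sequence: 8 steps (steps 1 to 6, 8 and 9); step 7 is a one-step side branch.

Steps most likely to fail:

1. Step 8. Several processes can go wrong:
   - The ketene may revert to 14 or be consumed by self-condensation or traces of water faster than the styrene traps it.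
   - The strong acid may start cationic oligomerisation of the electron-rich styrene.
   - Light absorbed by the flavanone chromophores may open ring C to the chalcone and so erode C-2'' and the new C-2.
   - Facial selectivity may be poor, giving both C-2 epimers.

   The fallback sets out from 10 (with starting material 1 for the partner) and comes back at 16, forming the C2–C1' bond instead by the known reaction type of step 4. Aniline 10 would be diazotised as in step 6 to 11, which with B2(OH)4 in MeOH (metal-free borylation of a diazonium salt) should give [4-({(2S)-5,7-bis(benzyloxy)-2-[4-(benzyloxy)phenyl]-4-oxo-3,4-dihydro-2H-chromen-6-yl}oxy)phenyl]boronic acid F1. In parallel, 1 would be heated with N,N-dimethylformamide dimethyl acetal to (E)-1-[4,6-bis(benzyloxy)-2-hydroxyphenyl]-3-(dimethylamino)prop-2-en-1-one F2 and cyclised with HCl to 5,7-bis(benzyloxy)-4H-chromen-4-one F3. Conjugate addition of F1 to F3 with Pd(OCOCF3)2 and (R)-4-tert-butyl-2-(pyridin-2-yl)-4,5-dihydrooxazole should then give 16 with C-2 set S by the ligand.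

2. Step 4. Insertion into the electron-rich, peri-substituted chromone may be slow, so that protodeboronation of 8 wins, or the facial selectivity may be insufficient.

   The fallback sets out from 5 and comes back at 9. Claisen–Schmidt condensation of 5 with 4-(benzyloxy)benzaldehyde (KOH, EtOH) should give (E)-1-[4,6-bis(benzyloxy)-2-hydroxy-5-(4-nitrophenoxy)phenyl]-3-[4-(benzyloxy)phenyl]prop-2-en-1-one F4. Oxa-Michael closure (NaOAc, EtOH, reflux) should give rac-5,7-bis(benzyloxy)-2-[4-(benzyloxy)phenyl]-6-(4-nitrophenoxy)-2,3-dihydro-4H-chromen-4-one F5. Kinetic resolution by asymmetric transfer hydrogenation (RuCl(p-cymene)[(R,R)-TsDPEN] or its enantiomer, HCO2H/Et3N) would reduce the 2R ketone to (2R,4R)-5,7-bis(benzyloxy)-2-[4-(benzyloxy)phenyl]-6-(4-nitrophenoxy)-3,4-dihydro-2H-chromen-4-ol F6 and leave 9, at the price of at most half of the material.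

3. Step 1. The Elbs oxidation may stop at low conversion, over-oxidise the electron-rich ring, or lose benzyl groups during the acid hydrolysis of the sulfate.

   The fallback sets out from 1 and comes back at 3. Teuber oxidation of 1 with (KSO3)2NO in phosphate-buffered aqueous acetone should give 2-acetyl-3,5-bis(benzyloxy)cyclohexa-2,5-diene-1,4-dione F7, which Na2S2O4 (EtOAc/H2O) should reduce to hydroquinone 3.

**Further compounds**

F1 | step 8 | [4-({(2S)-5,7-bis(benzyloxy)-2-[4-(benzyloxy)phenyl]-4-oxo-3,4-dihydro-2H-chromen-6-yl}oxy)phenyl]boronic acid | O=C1C[C@@H](c2ccc(OCc3ccccc3)cc2)Oc2cc(OCc3ccccc3)c(Oc3ccc(cc3)B(O)O)c(OCc3ccccc3)c12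
F2 | step 8 | (E)-1-[4,6-bis(benzyloxy)-2-hydroxyphenyl]-3-(dimethylamino)prop-2-en-1-one | CN(C)/C=C/C(=O)c1c(O)cc(OCc2ccccc2)cc1OCc1ccccc1
F3 | step 8 | 5,7-bis(benzyloxy)-4H-chromen-4-one | O=c1ccoc2cc(OCc3ccccc3)cc(OCc3ccccc3)c12
F4 | step 4 | (E)-1-[4,6-bis(benzyloxy)-2-hydroxy-5-(4-nitrophenoxy)phenyl]-3-[4-(benzyloxy)phenyl]prop-2-en-1-one | O=C(/C=C/c1ccc(OCc2ccccc2)cc1)c1c(O)cc(OCc2ccccc2)c(Oc2ccc(cc2)[N+](=O)[O-])c1OCc1ccccc1
F5 | step 4 | rac-5,7-bis(benzyloxy)-2-[4-(benzyloxy)phenyl]-6-(4-nitrophenoxy)-2,3-dihydro-4H-chromen-4-one | O=C1CC(c2ccc(OCc3ccccc3)cc2)Oc2cc(OCc3ccccc3)c(Oc3ccc(cc3)[N+](=O)[O-])c(OCc3ccccc3)c12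
F6 | step 4 | (2R,4R)-5,7-bis(benzyloxy)-2-[4-(benzyloxy)phenyl]-6-(4-nitrophenoxy)-3,4-dihydro-2H-chromen-4-ol | O[C@@H]1C[C@H](c2ccc(OCc3ccccc3)cc2)Oc2cc(OCc3ccccc3)c(Oc3ccc(cc3)[N+](=O)[O-])c(OCc3ccccc3)c21
F7 | step 1 | 2-acetyl-3,5-bis(benzyloxy)cyclohexa-2,5-diene-1,4-dione | CC(=O)C1=C(OCc2ccccc2)C(=O)C(OCc2ccccc2)=CC1=O
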